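Slowness comes first: past the opening drop, the substrates in birch and oak sink by a few points a minute. What does that loss become?

| setting | birch | oak | flask |
|---|---|---|---|
| left-handed substrate | 18 mM | 18 mM | 18 mM |
| right-handed substrate | 18 mM | 18 mM | 18 mM |
| solid reagent | 36 mM | 81 mM | 54.0 mM |
| remark | run made earlier | run made earlier |  |
| time |  |  | 4.0 min |

- birch (time / min: left-handed substrate / %, right-handed substrate / %, left-handed product / %): 0.500: 42.2, 42.6, 0.6; 1.00: 40.3, 41.6, 1.4; 1.50: 39.2, 38.7, 2.1; 2.00: 37.4, 37.7, 3.3; 2.50: 35.9, 35.6, 4.5; 3.00: 34.9, 34.0, 5.1
- oak (time / min: left-handed substrate / %, right-handed substrate / %, left-handed product / %): 0.250: 43.3, 43.0, 0.4; 0.417: 43.1, 43.2, 0; 0.667: 42.6, 41.6, 1.0; 1.33: 39.6, 39.3, 1.7; 2.00: 37.3, 37.0, 2.6; 3.00: 34.4, 34.4, 4.8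

(each reading ± 0.5 percentage points)

- coupling partner is single-handed; left-handed substrate and right-handed substrate are mirror images of each other, charged as a racemate, each of them at the stated concentration
- solid, in amounts per volume of the solution: solid reagent
- at the start none of the solid reagent is in solution
- what has gone into achiral form counts as reacted
- an excess is the difference of the two amounts in percent of their sum
- an excess is below zero if the other one leads
- the handed part of coupling partner does not stay in what it makes, so the products of the two hands are mirror images too

- part of the left-handed substrate and right-handed substrate charged together that has reacted at 4.0 min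
- excess of left-handed product over right-handed product in the product at 4.0 min
- excess of right-handed substrate over left-handed substrate among what is left of the two at 4.0 min

Which charge is the limiting reagent? The substrates, 36.0 mM together, are less than the 54.0 mM of solid reagent. So I write their balance: what leaves the pair is achiral form, product of either hand, or something unread.

How fast does the pair fall? In birch, from first reading to last, 0.0636 min⁻¹ as a fraction of the charge. In oak, 0.0636 min⁻¹.

Does the solid matter? Between these two charges the slopes match. The flask's charge lies between them, so I carry the birch slope over.

Your c? Running birch on from its last reading, I reckon 37.5%.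

And eS? The hands read alike within the scatter of 0.5 percentage points, so I say near zero.

Now eP. Was right-handed product ever read? No, and that is the weak spot. Left-handed product, run on the same way, reaches 6.90%. The unread loss, what the pair has lost less the left-handed product, is then 30.6%. If it were right-handed product throughout, eP would be −63.2%. Any other share in it raises eP, so I give that floor and no single figure.

The forecast gives c 37% and eS 0%, and for eP it commits to a single figure, −46%, on the ground that “right-handed product forms at about 4.7 points/min”.

The flask gives c 38.1%, eP 31.9%, eS 0.146%.

    2 coupling partner → self-condensation product (k = 1.05 M⁻¹ s⁻¹)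
    coupling partner + right-handed substrate → right-handed product (k = 0.349 M⁻¹ s⁻¹)
    left-handed substrate ⇌ achiral form (K = 0.270, k = 0.155 s⁻¹)
    achiral form → waste (k = 0.00824 s⁻¹)
    coupling partner + left-handed substrate → left-handed product (k = 0.678 M⁻¹ s⁻¹)
    coupling partner ⇌ dormant form (K = 1.90, k = 0.00570 s⁻¹)
    right-handed substrate ⇌ achiral form (K = 0.270, k = 0.155 s⁻¹)
    solid reagent ⇌ coupling partner, rate k8*(cs8 - [coupling partner]) while solid is left; crystals form when [coupling partner] > cs8 (solubility = 3.90 mM, k = 0.0101 s⁻¹)

The flask's unread loss at 4.0 min is 31.5%, against my 30.6%. It holds achiral form 8.31%, right-handed product 3.40% and waste 19.8%, so waste is its largest share. Right-handed product stays below the left-handed 6.59%. The neighbouring flask, charged with 140 mM of solid reagent, gets the same reckoning, 30.6%. Its unread loss is 31.5%, with waste 19.8%, and its eP is 31.9%.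

The data are simulated on assumed constants; noise was put on by code.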